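**Retrosynthetic overview**
1. Target 19 comes from 17 by global deprotection (two aryl silyl ethers, one MOM ether).
2. The prenyl group is put on C5 of aldehyde 13 by directed ortho-metalation between the 4-OMOM and 6-OMe groups, with the formyl group masked in the flask; the formyl group comes from the C3 iodide of 10.
3. The furan ring is the only ring made (both benzene rings are bought). It is closed by iodocyclisation of diarylalkyne 9: either of the two equivalent MOM-ether oxygens of symmetric ring A attacks, so O1 and O4 differentiate themselves and C3 is marked with iodine.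
4. 9 comes from Sonogashira coupling of iodide 4 (from 5-methoxyresorcinol) with alkyne 8 (from 2,4-dihydroxybenzaldehyde).

Assumption: the target has no stereocentre and no stereogenic double bond, so it is achiral and needs no stereocontrol; racemic carbinol-type carbons occur only in the transient intermediates 7, 12, 14, 15 and 16.

Step 1
Reactants: 1 5-methoxybenzene-1,3-diol (5-methoxyresorcinol)
Product: 2 1-methoxy-3,5-bis(methoxymethoxy)benzene
Conditions: MOMCl (2.6 equiv), i-Pr2NEt (3.2 equiv), CH2Cl2, 0 °C to rt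
Reagents that add atoms: chloromethyl methyl ether, COCCl
Why: Base-mediated O-alkylation (MOM protection) of both phenols; the two acetal ethers later act as ortho-directing groups, as the cyclising oxygen and as the protecting group on the C4 oxygen, and no stereocentre is formed.

Step 2
Reactants: 2 1-methoxy-3,5-bis(methoxymethoxy)benzene
Product: 4 2-iodo-5-methoxy-1,3-bis(methoxymethoxy)benzene, via aryllithium 3 (not isolated)
Conditions: n-BuLi (1.1 equiv), THF, 0 °C, 1 h; then I2 (1.2 equiv), −78 °C to rt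
Reagents that add atoms: iodine, II
Why: Directed ortho-metalation: the position flanked by both MOM ethers is lithiated by chelation-assisted deprotonation and the aryllithium is trapped with iodine, which places the halogen on the future C3a; no stereocentre.

Step 3
Reactants: 5 2,4-dihydroxybenzaldehyde
Product: 6 2,4-bis(triisopropylsilyloxy)benzaldehyde
Conditions: i-Pr3SiOTf (2.4 equiv), 2,6-lutidine (3 equiv), CH2Cl2, 0 °C to rt
Reagents that add atoms: triisopropylsilyl trifluoromethanesulfonate, CC(C)[Si](C(C)C)(C(C)C)OS(=O)(=O)C(F)(F)F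
Why: Silylation of both phenols with the silyl triflate (needed for the hydrogen-bonded 2-OH); the bulky silyl ethers are non-nucleophilic in the later iodocyclisation and do not direct lithiation.

Step 4
Reactants: 6 2,4-bis(triisopropylsilyloxy)benzaldehyde
Product: 8 1-ethynyl-2,4-bis(triisopropylsilyloxy)benzene, via diazo alkoxide 7 (not isolated)
Conditions: Me3SiCHN2 (1.2 equiv), LiN(i-Pr)2 (1.2 equiv), THF, −78 °C, then rt
Reagents that add atoms: trimethylsilyldiazomethane, C[Si](C)(C)C=[N+]=[N-]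
Why: Colvin rearrangement (Seyferth–Gilbert-type one-carbon homologation): the lithiated diazo reagent adds to the aldehyde, Peterson elimination and loss of N2 give an alkylidene carbene that rearranges to the terminal alkyne under non-protic conditions that spare the aryl silyl ethers.

Step 5
Reactants: 4 2-iodo-5-methoxy-1,3-bis(methoxymethoxy)benzene; 8 1-ethynyl-2,4-bis(triisopropylsilyloxy)benzene
Product: 9 2-{[2,4-bis(triisopropylsilyloxy)phenyl]ethynyl}-5-methoxy-1,3-bis(methoxymethoxy)benzene
Conditions: PdCl2(PPh3)2 (5 mol%), CuI (10 mol%), Et3N, DMF, 65 °C, argon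
Reagents that add atoms: none
Why: Sonogashira coupling of the aryl iodide with the terminal alkyne; with no free phenol present the diarylalkyne does not cyclise.

Step 6
Reactants: 9 2-{[2,4-bis(triisopropylsilyloxy)phenyl]ethynyl}-5-methoxy-1,3-bis(methoxymethoxy)benzene
Product: 10 2-[2,4-bis(triisopropylsilyloxy)phenyl]-3-iodo-6-methoxy-4-(methoxymethoxy)benzofuran
Conditions: I2 (2 equiv), NaHCO3 (3 equiv), CH2Cl2, rt, dark; aq. Na2S2O3 work-up
Reagents that add atoms: iodine, II
Why: Larock-type electrophilic 5-endo-dig iodocyclisation: the iodonium-activated alkyne is attacked by one of the two symmetry-equivalent MOM-ether oxygens of ring A and the oxonium ion loses its methoxymethyl group to iodide, which forms the furan ring, marks C3 with iodine and leaves the other MOM ether on O4 (the silyl ether oxygen of ring B does not compete).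

Step 7
Reactants: 10 2-[2,4-bis(triisopropylsilyloxy)phenyl]-3-iodo-6-methoxy-4-(methoxymethoxy)benzofuran
Product: 13 2-[2,4-bis(triisopropylsilyloxy)phenyl]-6-methoxy-4-(methoxymethoxy)benzofuran-3-carbaldehyde, via arylmagnesium chloride 11 (not isolated), via magnesium aminoalkoxide 12 (not isolated)
Conditions: i-PrMgCl·LiCl (1.3 equiv), THF, −20 to 0 °C; then DMF (3 equiv), 0 °C to rt; aq. NH4Cl
Reagents that add atoms: N,N-dimethylformamide, CN(C)C=O
Why: Iodine–magnesium exchange followed by Bouveault formylation with DMF; the arylmagnesium is stable towards the ring opening known for 3-lithiobenzofurans, and the iodide fixes the formyl group at C3, where an electrophilic formylation would have to compete with the highly activated C7.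

Step 8
Reactants: 13 2-[2,4-bis(triisopropylsilyloxy)phenyl]-6-methoxy-4-(methoxymethoxy)benzofuran-3-carbaldehyde
Product: 17 2-[2,4-bis(triisopropylsilyloxy)phenyl]-6-methoxy-4-(methoxymethoxy)-5-(3-methylbut-2-en-1-yl)benzofuran-3-carbaldehyde, via lithium aminoalkoxide 14 (not isolated), via C5-lithiated aminoalkoxide 15 (not isolated), via C5-prenylated aminoalkoxide 16 (not isolated)
Conditions: lithium 4-methylpiperazin-1-ide (1.2 equiv, from 1-methylpiperazine and n-BuLi), THF, −20 °C; then n-BuLi (2 equiv), TMEDA, −20 to 0 °C, 2 h; then prenyl bromide (3 equiv), −78 °C to rt; aq. NH4Cl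
Reagents that add atoms: 1-bromo-3-methylbut-2-ene (prenyl bromide), CC(C)=CCBr
Why: Comins in situ protection of the aldehyde as an α-amino alkoxide, then directed ortho-metalation at C5 (the only site flanked by the MOM ether and the methoxy group) and SN2 allylation of the aryllithium with prenyl bromide; aqueous work-up returns the aldehyde, and the racemic aminal carbon is lost again.

Step 9
Reactants: 17 2-[2,4-bis(triisopropylsilyloxy)phenyl]-6-methoxy-4-(methoxymethoxy)-5-(3-methylbut-2-en-1-yl)benzofuran-3-carbaldehyde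
Product: 19 2-(2,4-dihydroxyphenyl)-4-hydroxy-6-methoxy-5-(3-methylbut-2-en-1-yl)benzofuran-3-carbaldehyde (target), via desilylated diphenol 18 (not isolated)
Conditions: Bu4NF (2.5 equiv), THF, 0 °C, 30 min; then 2 M aq. HCl, 40 °C; work-up at pH 5–6
Reagents that add atoms: none
Why: Fluoride cleaves both aryl silyl ethers and dilute aqueous acid then hydrolyses the MOM acetal next to the formyl group under conditions mild enough to spare the ortho-prenyl phenol; any lactol formed with the 2'-OH reverts to the hydroxy aldehyde on work-up, and the product is achiral.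

**Compound list**
1 | 5-methoxybenzene-1,3-diol (5-methoxyresorcinol) | COc1cc(O)cc(O)c1 | starting material
2 | 1-methoxy-3,5-bis(methoxymethoxy)benzene | COCOc1cc(OC)cc(OCOC)c1 | intermediate
3 | [4-methoxy-2,6-bis(methoxymethoxy)phenyl]lithium (not isolated) | [Li]c1c(OCOC)cc(OC)cc1OCOC | intermediate
4 | 2-iodo-5-methoxy-1,3-bis(methoxymethoxy)benzene | COCOc1cc(OC)cc(OCOC)c1I | intermediate
5 | 2,4-dihydroxybenzaldehyde | O=Cc1ccc(O)cc1O | starting material
6 | 2,4-bis(triisopropylsilyloxy)benzaldehyde | O=Cc1ccc(O[Si](C(C)C)(C(C)C)C(C)C)cc1O[Si](C(C)C)(C(C)C)C(C)C | intermediate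
7 | lithium 1-[2,4-bis(triisopropylsilyloxy)phenyl]-2-diazo-2-(trimethylsilyl)ethanolate (racemic, not isolated) | [Li]OC(c1ccc(O[Si](C(C)C)(C(C)C)C(C)C)cc1O[Si](C(C)C)(C(C)C)C(C)C)C(=[N+]=[N-])[Si](C)(C)C | intermediate
8 | 1-ethynyl-2,4-bis(triisopropylsilyloxy)benzene | C#Cc1ccc(O[Si](C(C)C)(C(C)C)C(C)C)cc1O[Si](C(C)C)(C(C)C)C(C)C | intermediate
9 | 2-{[2,4-bis(triisopropylsilyloxy)phenyl]ethynyl}-5-methoxy-1,3-bis(methoxymethoxy)benzene | COCOc1cc(OC)cc(OCOC)c1C#Cc1ccc(O[Si](C(C)C)(C(C)C)C(C)C)cc1O[Si](C(C)C)(C(C)C)C(C)C | intermediate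
10 | 2-[2,4-bis(triisopropylsilyloxy)phenyl]-3-iodo-6-methoxy-4-(methoxymethoxy)benzofuran | COCOc1cc(OC)cc2oc(-c3ccc(O[Si](C(C)C)(C(C)C)C(C)C)cc3O[Si](C(C)C)(C(C)C)C(C)C)c(I)c12 | intermediate
11 | {2-[2,4-bis(triisopropylsilyloxy)phenyl]-6-methoxy-4-(methoxymethoxy)benzofuran-3-yl}magnesium chloride (not isolated) | COCOc1cc(OC)cc2oc(-c3ccc(O[Si](C(C)C)(C(C)C)C(C)C)cc3O[Si](C(C)C)(C(C)C)C(C)C)c([Mg]Cl)c12 | intermediate
12 | chloromagnesium (dimethylamino){2-[2,4-bis(triisopropylsilyloxy)phenyl]-6-methoxy-4-(methoxymethoxy)benzofuran-3-yl}methanolate (racemic, not isolated) | COCOc1cc(OC)cc2oc(-c3ccc(O[Si](C(C)C)(C(C)C)C(C)C)cc3O[Si](C(C)C)(C(C)C)C(C)C)c(C(O[Mg]Cl)N(C)C)c12 | intermediate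
13 | 2-[2,4-bis(triisopropylsilyloxy)phenyl]-6-methoxy-4-(methoxymethoxy)benzofuran-3-carbaldehyde | COCOc1cc(OC)cc2oc(-c3ccc(O[Si](C(C)C)(C(C)C)C(C)C)cc3O[Si](C(C)C)(C(C)C)C(C)C)c(C=O)c12 | intermediate
14 | lithium {2-[2,4-bis(triisopropylsilyloxy)phenyl]-6-methoxy-4-(methoxymethoxy)benzofuran-3-yl}(4-methylpiperazin-1-yl)methanolate (racemic, not isolated) | COCOc1cc(OC)cc2oc(-c3ccc(O[Si](C(C)C)(C(C)C)C(C)C)cc3O[Si](C(C)C)(C(C)C)C(C)C)c(C(O[Li])N4CCN(C)CC4)c12 | intermediate
15 | 5-lithio derivative of 14 (racemic, not isolated) | COCOc1c([Li])c(OC)cc2oc(-c3ccc(O[Si](C(C)C)(C(C)C)C(C)C)cc3O[Si](C(C)C)(C(C)C)C(C)C)c(C(O[Li])N4CCN(C)CC4)c12 | intermediate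
16 | 5-(3-methylbut-2-en-1-yl) derivative of 14 (racemic, not isolated) | COCOc1c(CC=C(C)C)c(OC)cc2oc(-c3ccc(O[Si](C(C)C)(C(C)C)C(C)C)cc3O[Si](C(C)C)(C(C)C)C(C)C)c(C(O[Li])N4CCN(C)CC4)c12 | intermediate
17 | 2-[2,4-bis(triisopropylsilyloxy)phenyl]-6-methoxy-4-(methoxymethoxy)-5-(3-methylbut-2-en-1-yl)benzofuran-3-carbaldehyde | COCOc1c(CC=C(C)C)c(OC)cc2oc(-c3ccc(O[Si](C(C)C)(C(C)C)C(C)C)cc3O[Si](C(C)C)(C(C)C)C(C)C)c(C=O)c12 | intermediate
18 | 2-(2,4-dihydroxyphenyl)-6-methoxy-4-(methoxymethoxy)-5-(3-methylbut-2-en-1-yl)benzofuran-3-carbaldehyde (not isolated) | COCOc1c(CC=C(C)C)c(OC)cc2oc(-c3ccc(O)cc3O)c(C=O)c12 | intermediate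
19 | 2-(2,4-dihydroxyphenyl)-4-hydroxy-6-methoxy-5-(3-methylbut-2-en-1-yl)benzofuran-3-carbaldehyde (achiral) | COc1cc2oc(-c3ccc(O)cc3O)c(C=O)c2c(O)c1CC=C(C)C | target

**Step count**
Total: 9 steps. Longest linear sequence: 7 steps (1 → 2 → 4 → 9 → 10 → 13 → 17 → 19; the branch from 5 is equally long).

**Steps most likely to fail, with fallbacks**

Step 8 is the weakest step. Lithiation may also occur at C7 (between the methoxy group and the ring oxygen), and the amino alkoxide may not survive excess n-BuLi. The fallback sets out from 13 and replaces the metalation by a Claisen rearrangement. The MOM ether next to the formyl group is hydrolysed with 1 M aq. HCl in THF at rt to give the 4-hydroxy aldehyde F1. The free phenol is then O-alkylated with methyl 2-methylbut-3-en-2-yl carbonate and Pd(PPh3)4 (zerovalent palladium, branched-selective Tsuji–Trost etherification) in THF at 0 °C to give the 1,1-dimethylallyl ether F2. Heating in toluene at 110 °C brings about the aromatic Claisen rearrangement, which can deliver the allyl unit only to C5 because C3a is a ring-fusion carbon, and gives the 4-hydroxy-5-prenyl aldehyde F3. Bu4NF in THF then removes both silyl ethers, so this fallback comes back to the route at 19.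

Step 6 relies on an acetal-type ether oxygen as the nucleophile in the iodocyclisation; with I2 alone the MOM ether may react slowly or the alkyne may simply add iodine. The fallback sets out from 9. Both MOM ethers are hydrolysed with 2 M aq. HCl in THF at 35 °C (the silyl ethers survive) to give the alkynylresorcinol F4. Its free phenol is cyclised with I2 and NaHCO3 in MeCN at 0 °C (iodocyclisation of an o-alkynylphenol; the two hydroxyl groups are equivalent) to give the 3-iodo-4-hydroxybenzofuran F5. Re-protection with MOMCl and i-Pr2NEt in CH2Cl2 comes back to the route at 10.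

Step 5 couples a very electron-rich aryl iodide carrying two ortho substituents with a hindered alkyne, so slow oxidative addition and copper-mediated alkyne dimerisation are the likely failure. The fallback sets out from 8 and 4 and uses a copper-free Negishi alkynylation. Alkyne 8 is deprotonated with n-BuLi in THF at −78 °C to give the lithium acetylide F6, which is transmetalated with ZnCl2 to the alkynylzinc chloride F7. Coupling of F7 with 4 under Pd(PPh3)4 (zerovalent palladium) in THF at 60 °C comes back to the route at 9.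

**Further compounds**
F1 | step 8 | 2-[2,4-bis(triisopropylsilyloxy)phenyl]-4-hydroxy-6-methoxybenzofuran-3-carbaldehyde | Oc1cc(OC)cc2oc(-c3ccc(O[Si](C(C)C)(C(C)C)C(C)C)cc3O[Si](C(C)C)(C(C)C)C(C)C)c(C=O)c12
F2 | step 8 | 2-[2,4-bis(triisopropylsilyloxy)phenyl]-6-methoxy-4-[(2-methylbut-3-en-2-yl)oxy]benzofuran-3-carbaldehyde | C=CC(C)(C)Oc1cc(OC)cc2oc(-c3ccc(O[Si](C(C)C)(C(C)C)C(C)C)cc3O[Si](C(C)C)(C(C)C)C(C)C)c(C=O)c12
F3 | step 8 | 2-[2,4-bis(triisopropylsilyloxy)phenyl]-4-hydroxy-6-methoxy-5-(3-methylbut-2-en-1-yl)benzofuran-3-carbaldehyde | Oc1c(CC=C(C)C)c(OC)cc2oc(-c3ccc(O[Si](C(C)C)(C(C)C)C(C)C)cc3O[Si](C(C)C)(C(C)C)C(C)C)c(C=O)c12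
F4 | step 6 | 2-{[2,4-bis(triisopropylsilyloxy)phenyl]ethynyl}-5-methoxybenzene-1,3-diol | COc1cc(O)c(C#Cc2ccc(O[Si](C(C)C)(C(C)C)C(C)C)cc2O[Si](C(C)C)(C(C)C)C(C)C)c(O)c1
F5 | step 6 | 2-[2,4-bis(triisopropylsilyloxy)phenyl]-3-iodo-6-methoxybenzofuran-4-ol | Oc1cc(OC)cc2oc(-c3ccc(O[Si](C(C)C)(C(C)C)C(C)C)cc3O[Si](C(C)C)(C(C)C)C(C)C)c(I)c12
F6 | step 5 | lithium [2,4-bis(triisopropylsilyloxy)phenyl]acetylide | [Li]C#Cc1ccc(O[Si](C(C)C)(C(C)C)C(C)C)cc1O[Si](C(C)C)(C(C)C)C(C)C
F7 | step 5 | {[2,4-bis(triisopropylsilyloxy)phenyl]ethynyl}zinc chloride | Cl[Zn]C#Cc1ccc(O[Si](C(C)C)(C(C)C)C(C)C)cc1O[Si](C(C)C)(C(C)C)C(C)C
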